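## Retrosynthetic overview

1. Target 28 ⇐ mild acid hydrolysis of the masked ene-dial 27 (2-acetoxy-5-menthyloxy-3-alkylidene-tetrahydrofuran) ⇐ DIBAL-H, then Ac2O, from the α-alkylidene γ-lactone 25 fused to the nine-membered ring.
2. Nine-membered carbocycle (last ring formed) ⇐ intramolecular Horner–Wadsworth–Emmons closure of C7=C8 from the α-phosphono lactone / β,γ-unsaturated aldehyde 24.
3. C2–C3 ⇐ acylation of the lithiated (E)-allylic sulfone 15 (C3–C7, E-C4=C5 preset) by the East lactone of 19, then desulfonylation and CBS reduction (sets C2).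
4. C1–C9 ⇐ Michael addition of the enolate of (S)-lactone 6 to (5R)-menthyloxybutenolide 9 with in-situ C-phosphonylation (sets C1 and C9; C10 comes from a CuH reduction). Building blocks 6, 9 and 15 (12, 17 and 19 non-hydrogen atoms) are joined in steps 10–11.
5. Ring order: East γ-lactone (from tetronic acid) and West butenolide (from furfural) first, then the cyclononadiene; the West lactone is opened at the very end.

Assumption and locants: (−)-menthol is a recoverable chiral auxiliary, PhSO2 and P(O)(OEt)2 are traceless activating groups; target locants are ring C1 (CH carrying the side chain), C2 (CHOH), C3, C4 (C–CH3), C5, C6, C7, C8 (C–CHO, formyl C18), C9 (CH–CHO, formyl C19), side-chain C10 (CH) and C11 (CH2OAc); the target is (1R,2S,9R,10S), 4E, 7E.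

## Route

Step 1
Reactants: 1 tetronic acid
Product: 2 4-bromofuran-2(5H)-one
Conditions: (COBr)2 (1.2 equiv), DMF (cat.), CH2Cl2, 0 °C → rt
Reagents that add atoms: oxalyl bromide, O=C(Br)C(=O)Br
Why: Vilsmeier-type bromodehydroxylation of the vinylogous acid (addition–elimination) gives the β-bromo butenolide; no stereocentre is involved.

Step 2
Reactants: 3 5-bromo-2-methylpent-2-ene; 2 4-bromofuran-2(5H)-one
Product: 5 4-(4-methylpent-3-en-1-yl)furan-2(5H)-one, via homoprenylzinc bromide 4 (not isolated)
Conditions: 3, Zn dust, LiCl, THF, 50 °C; then 2, Pd(PPh3)4 (3 mol%), THF, 50 °C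
Reagents that add atoms: none
Why: Negishi sp3–sp2 cross-coupling at the β-bromo enoate carbon attaches the homoprenyl chain, the remote trisubstituted alkene being inert.

Step 3
Reactants: 5 4-(4-methylpent-3-en-1-yl)furan-2(5H)-one
Product: 6 (4S)-4-(4-methylpent-3-en-1-yl)dihydrofuran-2(3H)-one
Conditions: Cu(OAc)2 (5 mol%), (R)-p-Tol-BINAP (5 mol%), (EtO)2MeSiH (2 equiv), t-BuOH (2 equiv), toluene, 0 °C → rt
Reagents that add atoms: none
Why: CuH-catalysed asymmetric conjugate reduction delivers hydride to the β-carbon from the face selected by the chiral bisphosphine, setting C10 (4S; the ligand hand is the one chosen for this sense), while the isolated alkene is untouched.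

Step 4
Reactants: 7 furfural
Product: 8 5-hydroxyfuran-2(5H)-one (racemic)
Conditions: O2, rose bengal (cat.), MeOH, visible light, 20 °C
Reagents that add atoms: oxygen, O=O
Why: Singlet-oxygen [4+2] cycloaddition to the furan and methanolytic fragmentation of the endoperoxide expel the formyl carbon as methyl formate and leave the hydroxybutenolide.

Step 5
Reactants: 8 5-hydroxyfuran-2(5H)-one
Product: 9 (5R)-5-[(1R,2S,5R)-menthyloxy]furan-2(5H)-one
Conditions: (−)-menthol (1.1 equiv), CSA (cat.), toluene, reflux (Dean–Stark); crystallisation from petroleum ether, mother liquor re-equilibrated with cat. CSA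
Reagents that add atoms: (−)-menthol, CC(C)[C@@H]1CC[C@@H](C)C[C@H]1O
Why: Acid-catalysed acetalisation gives both C5 epimers, which interconvert under acid, so crystallisation-induced diastereomer enrichment delivers the (5R)-epimer.

Step 6
Reactants: 10 4-methylpent-3-en-1-ol
Product: 11 4-methylpent-3-enal
Conditions: Dess–Martin periodinane (1.2 equiv), CH2Cl2, 0 °C → rt; careful concentration
Reagents that add atoms: none
Why: Dess–Martin oxidation under neutral conditions gives the β,γ-unsaturated aldehyde without conjugation.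

Step 7
Reactants: 11 4-methylpent-3-enal
Product: 12 5,5-dimethoxy-2-methylpent-2-ene
Conditions: HC(OMe)3 (3 equiv), PPTS (5 mol%), CH2Cl2, rt
Reagents that add atoms: trimethyl orthoformate, COC(OC)OC
Why: Acid-catalysed acetalisation masks the future C7 aldehyde as a base-stable dimethyl acetal.

Step 8
Reactants: 12 5,5-dimethoxy-2-methylpent-2-ene
Product: 13 (2E)-5,5-dimethoxy-2-methylpent-2-en-1-ol
Conditions: SeO2 (0.3 equiv), t-BuOOH (2.5 equiv), salicylic acid (0.1 equiv), CH2Cl2, rt
Reagents that add atoms: tert-butyl hydroperoxide, CC(C)(C)OO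
Why: Selenium dioxide allylic oxidation (ene reaction then [2,3]-sigmatropic shift) hydroxylates only the methyl group trans to the chain, fixing the E-trisubstituted C4=C5 olefin.

Step 9
Reactants: 13 (2E)-5,5-dimethoxy-2-methylpent-2-en-1-ol
Product: 15 (E)-allylic phenyl sulfone, via allylic mesylate 14 (not isolated)
Conditions: MsCl, Et3N, CH2Cl2, −20 °C; then PhSO2Na (2 equiv), DMF, rt
Reagents that add atoms: sodium benzenesulfinate, [Na+].[O-]S(=O)c1ccccc1
Why: SN2 S-alkylation of sulfinate by the primary allylic mesylate gives the sulfone with the E geometry retained.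

Step 10
Reactants: 6 (4S)-4-(4-methylpent-3-en-1-yl)dihydrofuran-2(3H)-one; 9 (5R)-5-menthyloxyfuran-2(5H)-one
Product: 19 α-phosphono bis-lactone, via East-lactone lithium enolate 16 (not isolated), via Michael-adduct lithium enolate 17 (not isolated), via phosphinite bis-lactone 18 (not isolated)
Conditions: LDA (1.05 equiv), THF, −78 °C; 9, −78 °C, 1 h; ClP(OEt)2, −78 °C → rt; then 30% H2O2, 0 °C
Reagents that add atoms: diethyl chlorophosphite, CCOP(Cl)OCC; hydrogen peroxide, OO
Why: In this Michael addition the enolate reacts on the face anti to the homoprenyl group (C1 trans to C10) and the butenolide on the face anti to the menthyloxy group (C9), after which the new enolate is C-phosphonylated and the P(III) centre oxidised to the phosphonate.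

Step 11
Reactants: 19 α-phosphono bis-lactone; 15 (E)-allylic phenyl sulfone
Product: 21 β-keto sulfone with free C11–OH, via α-lithio sulfone 20 (not isolated)
Conditions: 15 (3.0 equiv), n-BuLi (2.9 equiv), THF, −78 °C; then 19, −78 → −20 °C; AcOH quench
Reagents that add atoms: none
Why: In this Julia-type acylation the first equivalent of carbanion deprotonates the acidic phosphonate (masking the West lactone as its enolate), the next opens the East lactone at C2 through the sulfone α-carbon, and the β-keto sulfone anion formed stops over-addition.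

Step 12
Reactants: 21 β-keto sulfone
Product: 22 β,γ-unsaturated C2 ketone
Conditions: SmI2 (3 equiv), THF–MeOH (20:1), −78 °C
Reagents that add atoms: none
Why: Reductive desulfonylation of the α-sulfonyl ketone proceeds through a samarium enolate whose kinetic α-protonation keeps the E-C4=C5 olefin out of conjugation.

Step 13
Reactants: 22 β,γ-unsaturated C2 ketone
Product: 23 (2S)-diol dimethyl acetal
Conditions: (R)-Me-CBS (0.5 equiv), catecholborane (3 equiv), toluene, −78 °C; MeOH, pH 7 buffer
Reagents that add atoms: none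
Why: Corey–Bakshi–Shibata reduction with the branched C1 side as the large group and the C3 methylene as the small one delivers hydride under reagent control to give the 2S carbinol.

Step 14
Reactants: 23 (2S)-diol dimethyl acetal
Product: 24 C7 aldehyde (diol phosphonate)
Conditions: PPTS (0.2 equiv), acetone–H2O (10:1), rt
Reagents that add atoms: water, O
Why: Mild acetal hydrolysis releases the β,γ-unsaturated aldehyde while the far less ionisable acyloxy-acetal (menthyl pseudo-ester) and the phosphonate survive.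

Step 15
Reactants: 24 C7 aldehyde (diol phosphonate)
Product: 25 cyclononadiene-fused α-alkylidene lactone
Conditions: syringe-pump addition to LiCl (10 equiv), i-Pr2NEt (5 equiv), MeCN, 1 mM, rt
Reagents that add atoms: none
Why: Intramolecular Horner–Wadsworth–Emmons olefination under Masamune–Roush conditions closes C7=C8, and the ring already holding the E-C4=C5 bond allows only the cis-in-ring (7E) alkylidene geometry.

Step 16
Reactants: 25 cyclononadiene-fused α-alkylidene lactone
Product: 26 lactol (C18 epimers)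
Conditions: DIBAL-H (3.5 equiv), CH2Cl2, −78 °C; Rochelle salt
Reagents that add atoms: none
Why: 1,2-Hydride reduction of the lactone stops at the lactol because the tetrahedral aluminate is stable at −78 °C, bringing C18 to the aldehyde oxidation level.

Step 17
Reactants: 26 lactol
Product: 27 C11 acetate / C18 anomeric acetate
Conditions: Ac2O (2.5 equiv), pyridine, CH2Cl2, 0 °C
Reagents that add atoms: acetic anhydride, CC(=O)OC(C)=O
Why: Acylation takes the primary C11–OH and the lactol OH while the hindered secondary C2–OH, flanked by the branched C1, is left free.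

Step 18
Reactants: 27 C11 acetate / C18 anomeric acetate
Product: 28 target CNP0284729.1
Conditions: AcOH–THF–H2O (3:1:1), 30 °C
Reagents that add atoms: water, O
Why: Acid hydrolysis of the mixed bis-acetal (anomeric acetate and menthyl acetal) unmasks both aldehydes without touching the primary acetate, and C2–OH cannot form a lactol because it is trans to C19 across the ring.

## Compound list

1 | tetronic acid (4-hydroxyfuran-2(5H)-one) | O=C1C=C(O)CO1 | starting material
2 | 4-bromofuran-2(5H)-one | O=C1C=C(Br)CO1 | intermediate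
3 | 5-bromo-2-methylpent-2-ene | CC(C)=CCCBr | starting material
4 | (4-methylpent-3-en-1-yl)zinc bromide | CC(C)=CCC[Zn]Br | intermediate
5 | 4-(4-methylpent-3-en-1-yl)furan-2(5H)-one | CC(C)=CCCC1=CC(=O)OC1 | intermediate
6 | (4S)-4-(4-methylpent-3-en-1-yl)dihydrofuran-2(3H)-one | O=C1C[C@H](CCC=C(C)C)CO1 | intermediate
7 | furfural | O=Cc1ccco1 | starting material
8 | 5-hydroxyfuran-2(5H)-one (racemic) | O=C1C=CC(O)O1 | intermediate
9 | (5R)-5-[(1R,2S,5R)-menthyloxy]furan-2(5H)-one | O=C1C=C[C@H](O[C@@H]2C[C@H](C)CC[C@H]2C(C)C)O1 | intermediate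
10 | 4-methylpent-3-en-1-ol | CC(C)=CCCO | starting material
11 | 4-methylpent-3-enal | CC(C)=CCC=O | intermediate
12 | 5,5-dimethoxy-2-methylpent-2-ene | CC(C)=CCC(OC)OC | intermediate
13 | (2E)-5,5-dimethoxy-2-methylpent-2-en-1-ol | OC/C(C)=C/CC(OC)OC | intermediate
14 | (2E)-5,5-dimethoxy-2-methylpent-2-en-1-yl methanesulfonate | CS(=O)(=O)OC/C(C)=C/CC(OC)OC | intermediate
15 | {[(2E)-5,5-dimethoxy-2-methylpent-2-en-1-yl]sulfonyl}benzene | O=S(=O)(C/C(C)=C/CC(OC)OC)c1ccccc1 | intermediate
16 | lithium enolate of lactone 6 | [Li]OC1=C[C@H](CCC=C(C)C)CO1 | intermediate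
17 | Michael-adduct lithium enolate (East lactone C3 bonded to West C4, trans to OMenth) | O=C1OC[C@@H](CCC=C(C)C)[C@@H]1[C@@H]2C=C(O[Li])O[C@H]2O[C@@H]3C[C@H](C)CC[C@H]3C(C)C | intermediate
18 | α-(diethoxyphosphanyl) bis-lactone (C8 epimers) | O=C1OC[C@@H](CCC=C(C)C)[C@@H]1[C@@H]2C(P(OCC)OCC)C(=O)O[C@H]2O[C@@H]3C[C@H](C)CC[C@H]3C(C)C | intermediate
19 | diethyl {(4S,5R)-5-[(1R,2S,5R)-menthyloxy]-4-[(3R,4S)-4-(4-methylpent-3-en-1-yl)-2-oxooxolan-3-yl]-2-oxooxolan-3-yl}phosphonate (C8 epimers) | O=C1OC[C@@H](CCC=C(C)C)[C@@H]1[C@@H]2C(P(=O)(OCC)OCC)C(=O)O[C@H]2O[C@@H]3C[C@H](C)CC[C@H]3C(C)C | intermediate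
20 | α-lithio derivative of sulfone 15 | [Li]C(/C(C)=C/CC(OC)OC)S(=O)(=O)c1ccccc1 | intermediate
21 | β-keto sulfone (C2 ketone, C3 sulfone epimers, C11–OH free; C1, C9, C10, C19 as in 19) | OC[C@@H](CCC=C(C)C)[C@@H](C(=O)C(/C(C)=C/CC(OC)OC)S(=O)(=O)c1ccccc1)[C@@H]2C(P(=O)(OCC)OCC)C(=O)O[C@H]2O[C@@H]3C[C@H](C)CC[C@H]3C(C)C | intermediate
22 | β,γ-unsaturated C2 ketone (4E) | OC[C@@H](CCC=C(C)C)[C@@H](C(=O)C/C(C)=C/CC(OC)OC)[C@@H]1C(P(=O)(OCC)OCC)C(=O)O[C@H]1O[C@@H]2C[C@H](C)CC[C@H]2C(C)C | intermediate
23 | (2S)-diol dimethyl acetal | OC[C@@H](CCC=C(C)C)[C@@H]([C@@H](O)C/C(C)=C/CC(OC)OC)[C@@H]1C(P(=O)(OCC)OCC)C(=O)O[C@H]1O[C@@H]2C[C@H](C)CC[C@H]2C(C)C | intermediate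
24 | C7 aldehyde (diol phosphonate) | OC[C@@H](CCC=C(C)C)[C@@H]([C@@H](O)C/C(C)=C/CC=O)[C@@H]1C(P(=O)(OCC)OCC)C(=O)O[C@H]1O[C@@H]2C[C@H](C)CC[C@H]2C(C)C | intermediate
25 | (4E,7E)-cyclononadiene fused to the α-alkylidene 5-menthyloxy γ-lactone (C2–OH, C11–OH free) | OC[C@@H](CCC=C(C)C)[C@H]1[C@@H](O)C/C(C)=C/C/C=C2/C(=O)O[C@@H](O[C@@H]3C[C@H](C)CC[C@H]3C(C)C)[C@H]12 | intermediate
26 | lactol of 25 (C18 epimers) | OC[C@@H](CCC=C(C)C)[C@H]1[C@@H](O)C/C(C)=C/C/C=C2/C(O)O[C@@H](O[C@@H]3C[C@H](C)CC[C@H]3C(C)C)[C@H]12 | intermediate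
27 | C11 acetate / C18 anomeric acetate (C18 epimers) | CC(=O)OC[C@@H](CCC=C(C)C)[C@H]1[C@@H](O)C/C(C)=C/C/C=C2/C(OC(C)=O)O[C@@H](O[C@@H]3C[C@H](C)CC[C@H]3C(C)C)[C@H]12 | intermediate
28 | CNP0284729.1, (1R,2S,9R,10S,4E,7E)-hydroxy acetoxy ene-dial | CC(=O)OC[C@@H](CCC=C(C)C)[C@H]1[C@@H](O)C/C(C)=C/C/C=C(/C=O)[C@@H]1C=O | target

## Step count and risks

Total step count: 18. Longest linear sequence: 12 steps (1–3 then 10–18; equally 6–9 then 11–18).

Step 10 (Michael addition with C-phosphonylation). The lithium enolate may deprotonate the butenolide instead of adding to it, or the trapping may be inefficient. The fallback sets out from 6 and returns at 19. Lactone 6 is converted (LDA, TBSCl, THF, −78 °C) into the silyl ketene acetal F1, which is added to 9 under catalytic TBSOTf (CH2Cl2, −78 °C) as a Mukaiyama–Michael reaction with the same two anti facial preferences. Aqueous work-up gives the bis-lactone F2. Kinetic deprotonation of its only unhindered α-CH2 (LDA, −78 °C), then ClP(OEt)2 and H2O2, gives 19.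

Step 11 (acylation of the sulfone carbanion by the hindered East lactone next to the West pseudo-ester). Conversion may be low or the wrong carbonyl may react. The fallback sets out from 19 and returns at 21. Lactone 19 is treated with Me2AlN(OMe)Me (from MeONHMe·HCl and Me3Al, CH2Cl2, 0 °C → rt); the acidic phosphonate is deprotonated first, so only the East lactone is aminolysed, giving the hydroxy Weinreb amide F3. Excess 20 (THF, −78 °C) then gives 21 through the chelated tetrahedral intermediate.

Step 15 (nine-membered ring closure by HWE). This is the most likely failure: ring strain, dimerisation, or conjugation of the β,γ-unsaturated aldehyde. The fallback sets out from 24 and returns at 25. Wittig methylenation of the aldehyde (excess Ph3P=CH2, THF, −78 → 0 °C, the phosphonate carried as its anion) gives the 1,4-diene phosphonate F4. HWE reaction with aqueous formaldehyde (K2CO3, THF) gives the α-methylene lactone F5. Ring-closing metathesis (Hoveyda–Grubbs II, toluene, 1 mM, 80 °C) then forms C7=C8 with loss of ethylene, the ring again allowing only the cis-in-ring geometry, and gives 25.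

## Further compounds

F1 | step 10 | tert-butyl(dimethyl){[(4S)-4-(4-methylpent-3-en-1-yl)-4,5-dihydrofuran-2-yl]oxy}silane | CC(C)(C)[Si](C)(C)OC1=C[C@H](CCC=C(C)C)CO1
F2 | step 10 | bis-lactone without phosphonate (Michael adduct of 6 and 9) | O=C1OC[C@@H](CCC=C(C)C)[C@@H]1[C@@H]2CC(=O)O[C@H]2O[C@@H]3C[C@H](C)CC[C@H]3C(C)C
F3 | step 11 | hydroxy Weinreb amide from opening of the East lactone of 19 | OC[C@@H](CCC=C(C)C)[C@@H](C(=O)N(C)OC)[C@@H]1C(P(=O)(OCC)OCC)C(=O)O[C@H]1O[C@@H]2C[C@H](C)CC[C@H]2C(C)C
F4 | step 15 | 1,4-diene phosphonate (C7 aldehyde of 24 methylenated) | OC[C@@H](CCC=C(C)C)[C@@H]([C@@H](O)C/C(C)=C/CC=C)[C@@H]1C(P(=O)(OCC)OCC)C(=O)O[C@H]1O[C@@H]2C[C@H](C)CC[C@H]2C(C)C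
F5 | step 15 | α-methylene lactone triene | OC[C@@H](CCC=C(C)C)[C@@H]([C@@H](O)C/C(C)=C/CC=C)[C@@H]1C(=C)C(=O)O[C@H]1O[C@@H]2C[C@H](C)CC[C@H]2C(C)C
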